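Take the leftover first: subtract the impurity, 6.5 µM, from the free enzyme charged, 8.5 µM, and keep the remainder, 2.00 µM. Call it the leftover enzyme: the free enzyme still working once each impurity molecule has taken one enzyme molecule. This pairing is my assumption, and in it the impurity is the limiting reagent.

| flask | starting material | free enzyme | impurity | temperature | remark | time |
|---|---|---|---|---|---|---|
| violet | 0.050 M | 8.5 µM | 6.5 µM | 25 °C | the very flask that is asked about, followed so far |  |
| grey | 0.025 M | 8.5 µM | 6.5 µM | 25 °C | run made earlier |  |
| flask | 0.050 M | 8.5 µM | 6.5 µM | 25 °C |  | 6.0 h |

| run | time / h | product / % |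
|---|---|---|
| violet | 1.50 | 41.9 |
| violet | 3.00 | 48.2 |
| violet | 5.00 | 53.7 |
| violet | 6.00 | 55.7 |
| grey | 0.333 | 12.0 |
| grey | 0.833 | 18.7 |
| grey | 1.50 | 23.4 |
| grey | 2.50 | 27.4 |

(readings scatter by 0.3 percentage points)

- noon: change nothing and wait 3.0 h more
- dusk: at 6.0 h add free enzyme, 50.0 % of the amount charged, then wait 3.0 h
- summer: at 6.0 h raise the temperature by 15 K, then wait 3.0 h
- dawn: at 6.0 h take out 90 % of the product then present, then wait 3.0 h

- product taken out counts as made
- the numbers in the tables scatter with a standard deviation of 0.3 percentage points
- additions bring no volume worth counting
- the earlier runs do not show what temperature does; that part of a forecast is a guess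

- product, in percent of the starting material first charged, at 6.0 h
- the option that brings most further product ("none" if no option brings more than 2 percentage points) (noon / dusk / summer / dawn / none)
- product present, with what was taken out counted in, in percent of the starting material first charged, after noon
- product present, with what was taken out counted in, in percent of the starting material first charged, after dawn

Now set two numbers side by side. In the violet flask the impurity is one molecule to 7692 of starting material, which looks negligible, yet it equals 76.5 % of the enzyme charged. Clear this up by counting turnovers, the product made per working enzyme. At 6.00 h the violet flask holds 55.7 % of 0.050 M, which is 13900 turnovers per leftover enzyme. That count runs high, since some of the product may have been made before the impurity had taken its share of the enzyme. Even per enzyme charged it is still 3280 turnovers, so weigh the impurity against the enzyme and not against the starting material.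

Then reckon dusk. Suppose the impurity is used up by 6.0 h. The added 4.25 µM then stays working, and the violet flask holds 6.25 µM, or 3.12 times the leftover. Take the rate to follow the working enzyme, and dusk starts that many times faster than noon, so I commit to dusk.

The forecast gives 55.7 % (55.3 % to 56.1 %), 60 % after noon (59 % to 61.2 %) and 60.5 % after dawn (59 % to 64 %). It also picks dusk: “Fresh enzyme restores a large share of the lost activity”.

The violet flask gives 55.7 %, 60.5 % after noon and 60.5 % after dawn, and dusk brings 11 percentage points, against 4.8 points for noon, 4.8 points for dawn and 4.1 points for summer.

    free enzyme → unfolded enzyme (k = 3.60 × 10⁻⁴ /min, Ea = 216 kJ/mol)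
    starting material + free enzyme → product + free enzyme, rate k2*[starting material]^2.5*[free enzyme]/(1 + ([starting material]/Kh2)^2.5) (0.0950 M, k = 15000 /M².5/s, Ea = 24.0 kJ/mol)
    starting material ⇌ dormant form (K = 1.10, k = 0.00860 /min, Ea = 101 kJ/mol, ΔH = −35.0 kJ/mol)
    free enzyme + impurity → spent catalyst (k = 1.80 × 10⁵ /M/min, Ea = 38.0 kJ/mol)
    (constants at 25 °C)

By 0.600 h the violet flask held impurity at 0 % of its charge, spent catalyst at 76.5 % of the enzyme charged and free enzyme at 23.2 %, beside the leftover's 23.5 %. From then to 6.00 h that free enzyme, 20.6 % at the end, took the product from 32.1 % to 55.7 %, which is 5900 turnovers per leftover enzyme; the neighbour flask with 0.12 M of starting material, with the same 2.00 µM leftover, held 20.6 % free enzyme at that time and reached 75.1 %.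

The runs are simulated for substances that don't exist.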